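The route builds both phloroglucinol-type benzo rings (C4a to C8a of flavanone units A and B) from acyclic carbon at a late stage. In each ring C4a, which carries the C4 carbonyl, is flanked by hydroxylated C5 and by C8a bearing O1, and the C7 hydroxyl sits para to C4a; C4a and C8a can therefore come from an ynone and C5 to C8 from a 1,3-dioxygenated diene. One operation converts a bis(bromoalkynone), whose C2/C3 stereocentres are already in place as a silyl-protected tetrad, into a bis(2-bromo-4,6-dihydroxyphenyl) diketone by twofold Diels–Alder addition and loss of methanol; the bromine on each C8a then serves ring closure by the C2 oxygen.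

Key step: step 12

Remark: flavanone numbering is used for all intermediates. Unit A is the 4-methoxyphenyl half (C2 R, C3 S, 2,3-trans) and unit B the 4-hydroxyphenyl half (C2 R, C3 R, 2,3-cis). Both pyranone rings are closed with the C2–O bond intact, so the open-chain carbinols carry the configuration of the target. Compound 13 is taken as the commercial 0.5 M solution in THF.

Step 1
Reactants: 1 (R)-4-benzyl-1,3-oxazolidin-2-one; 2 methyl 4-chloro-4-oxobutanoate
Product: 3 methyl 4-[(4R)-4-benzyl-2-oxo-1,3-oxazolidin-3-yl]-4-oxobutanoate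
Conditions: n-BuLi, THF, −78 °C; then 2, −78 to 0 °C
Reagents that add atoms: none
Why: N-acylation of the lithiated oxazolidinone by the acid chloride is the standard loading of an Evans auxiliary and creates no stereocentre.

Step 2
Reactants: 3 methyl 4-[(4R)-4-benzyl-2-oxo-1,3-oxazolidin-3-yl]-4-oxobutanoate; 4 4-(benzyloxy)benzaldehyde
Product: 6 (4R)-4-benzyl-3-{[(2R,3R)-2-[4-(benzyloxy)phenyl]-5-oxooxolan-3-yl]carbonyl}-1,3-oxazolidin-2-one, via syn-aldol hydroxy ester 5 (not isolated)
Conditions: Bu2BOTf, iPr2NEt, CH2Cl2, 0 °C; 4, −78 to 0 °C; pH 7 buffer, H2O2, MeOH, 0 °C; PPTS (cat.), CH2Cl2, rt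
Reagents that add atoms: none
Why: Evans syn aldol: the Z-boron enolate of the imide (the ester is not enolized) adds to 4 through a chair transition state on the face remote from the benzyl group of the (R)-auxiliary, which sets C3(B) and C2(B) as R,R (syn), and the new hydroxyl then lactonizes onto the methyl ester to give the 2,3-trans lactone.

Step 3
Reactants: 6 (4R)-4-benzyl-3-{[(2R,3R)-2-[4-(benzyloxy)phenyl]-5-oxooxolan-3-yl]carbonyl}-1,3-oxazolidin-2-one
Product: 7 (2R,3R)-2-[4-(benzyloxy)phenyl]-5-oxooxolane-3-carboxylic acid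
Conditions: LiOH, H2O2, THF–H2O, 0 °C; Na2SO3; HCl to pH 2
Reagents that add atoms: hydrogen peroxide, OO
Why: Hydroperoxide hydrolysis of the N-acyl oxazolidinone attacks the exocyclic carbonyl selectively, the stereocentres are untouched, and any lactone opened by hydroxide recloses on acidification because only the five-membered ring is available.

Step 4
Reactants: 7 (2R,3R)-2-[4-(benzyloxy)phenyl]-5-oxooxolane-3-carboxylic acid; 8 4-methoxybenzaldehyde
Product: 9 (2R,3R,4S)-2-[4-(benzyloxy)phenyl]-4-[(R)-hydroxy(4-methoxyphenyl)methyl]-5-oxooxolane-3-carboxylic acid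
Conditions: LiN(SiMe3)2 (2.2 equiv), THF, −78 °C; ZnCl2; 8, −78 to −40 °C; AcOH
Reagents that add atoms: none
Why: Aldol addition of the carboxylate–lactone enolate dianion (the carboxylate prevents deprotonation at C3(B)): the aldehyde enters the enolate face anti to the neighbouring carboxylate, which fixes C3(A) trans to it, and the ring-locked enolate (α-substituent trans to O–metal) reacts through a chair Zimmerman–Traxler transition state, backed by equilibration of the chelated zinc aldolate, to the anti carbinol with C2(A) R.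

Step 5
Reactants: 9 (2R,3R,4S)-2-[4-(benzyloxy)phenyl]-4-[(R)-hydroxy(4-methoxyphenyl)methyl]-5-oxooxolane-3-carboxylic acid
Product: 10 (2R,3R,4S)-2-[4-(benzyloxy)phenyl]-4-[(R)-hydroxy(4-methoxyphenyl)methyl]-N-methoxy-N-methyl-5-oxooxolane-3-carboxamide
Conditions: MeNHOMe·HCl, EDC·HCl, HOBt (cat.), N-methylmorpholine, CH2Cl2, 0 °C to rt
Reagents that add atoms: N,O-dimethylhydroxylamine hydrochloride, CNOC.Cl
Why: Carbodiimide amide coupling converts the acid into the Weinreb amide; the amine outcompetes the hindered secondary hydroxyl, the trans arrangement of carboxyl and carbinol on the ring rules out a fused bis-lactone, and C3(B) already holds the stable trans,trans arrangement, so activation should not epimerize it.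

Step 6
Reactants: 10 (2R,3R,4S)-2-[4-(benzyloxy)phenyl]-4-[(R)-hydroxy(4-methoxyphenyl)methyl]-N-methoxy-N-methyl-5-oxooxolane-3-carboxamide
Product: 11 (2S,3R)-2-[(R)-hydroxy(4-methoxyphenyl)methyl]-3-[(R)-[4-(benzyloxy)phenyl](hydroxy)methyl]-N1,N4-dimethoxy-N1,N4-dimethylbutanediamide
Conditions: MeNHOMe·HCl, AlMe3, CH2Cl2, 0 °C to rt; aq. potassium sodium tartrate; crude used at once
Reagents that add atoms: N,O-dimethylhydroxylamine hydrochloride, CNOC.Cl
Why: Aminolysis of the lactone by the aluminium amide (Weinreb lactone opening) gives the second Weinreb amide and frees the C2(B) hydroxyl without breaking any bond to a stereocentre; the diol is silylated at once because it can relactonize.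

Step 7
Reactants: 11 (2S,3R)-2-[(R)-hydroxy(4-methoxyphenyl)methyl]-3-[(R)-[4-(benzyloxy)phenyl](hydroxy)methyl]-N1,N4-dimethoxy-N1,N4-dimethylbutanediamide
Product: 12 (2S,3R)-2-[(R)-(4-methoxyphenyl)(triethylsilyloxy)methyl]-3-[(R)-[4-(benzyloxy)phenyl](triethylsilyloxy)methyl]-N1,N4-dimethoxy-N1,N4-dimethylbutanediamide
Conditions: Et3SiOTf, 2,6-lutidine, CH2Cl2, −78 to 0 °C
Reagents that add atoms: triethylsilyl trifluoromethanesulfonate, CC[Si](CC)(CC)OS(=O)(=O)C(F)(F)F
Why: Silylation with a silyl triflate and a hindered pyridine base protects both benzylic hydroxyls in one operation and blocks relactonization under non-epimerizing conditions.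

Step 8
Reactants: 12 (2S,3R)-2-[(R)-(4-methoxyphenyl)(triethylsilyloxy)methyl]-3-[(R)-[4-(benzyloxy)phenyl](triethylsilyloxy)methyl]-N1,N4-dimethoxy-N1,N4-dimethylbutanediamide; 13 ethynylmagnesium bromide
Product: 14 (4S,5R)-4-[(R)-(4-methoxyphenyl)(triethylsilyloxy)methyl]-5-[(R)-[4-(benzyloxy)phenyl](triethylsilyloxy)methyl]octa-1,7-diyne-3,6-dione
Conditions: 13 (6 equiv), THF, 0 °C to rt; inverse quench into cold aq. NaHSO4–Et2O, 0 °C
Reagents that add atoms: none
Why: Weinreb ketone synthesis: each of the two amides takes up one ethynyl group from 13 as a magnesium-chelated tetrahedral adduct that collapses only on the acidic quench, so no second addition occurs at either carbonyl, the acid protonates the released N,O-dimethylhydroxylamine before it can add to the terminal ynones, and the weakly basic acetylide does not enolize C3.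

Step 9
Reactants: 14 (4S,5R)-4-[(R)-(4-methoxyphenyl)(triethylsilyloxy)methyl]-5-[(R)-[4-(benzyloxy)phenyl](triethylsilyloxy)methyl]octa-1,7-diyne-3,6-dione
Product: 15 (4S,5R)-1,8-dibromo-4-[(R)-(4-methoxyphenyl)(triethylsilyloxy)methyl]-5-[(R)-[4-(benzyloxy)phenyl](triethylsilyloxy)methyl]octa-1,7-diyne-3,6-dione
Conditions: NBS (2.2 equiv), AgNO3 (cat.), acetone, rt, dark; used at once
Reagents that add atoms: N-bromosuccinimide, O=C1CCC(=O)N1Br
Why: Silver-catalysed bromination of the two terminal alkynes (silver acetylides trapped by the N-bromo imide) gives the 1-bromoalkynes under neutral conditions that spare the silyl ethers, the electron-rich aryl rings and the enolizable C3 centres.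

Step 10
Reactants: 16 methyl acetoacetate
Product: 17 methyl 3-(trimethylsilyloxy)but-2-enoate (E/Z mixture)
Conditions: Me3SiCl, Et3N, hexane, rt
Reagents that add atoms: chlorotrimethylsilane, C[Si](C)(C)Cl
Why: Silyl enol ether formation from the enol of the β-keto ester under amine base is routine and involves no stereocentre.

Step 11
Reactants: 17 methyl 3-(trimethylsilyloxy)but-2-enoate
Product: 18 1-methoxy-1,3-bis(trimethylsilyloxy)buta-1,3-diene
Conditions: LiN(iPr)2, THF, −78 °C; Me3SiCl, −78 to 0 °C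
Reagents that add atoms: chlorotrimethylsilane, C[Si](C)(C)Cl
Why: Kinetic deprotonation of the allylic methyl group gives the extended ester enolate, whose O-silylation (silyl ketene acetal formation) delivers the 1,3-dioxygenated diene.

Step 12
Reactants: 15 (4S,5R)-1,8-dibromo-4-[(R)-(4-methoxyphenyl)(triethylsilyloxy)methyl]-5-[(R)-[4-(benzyloxy)phenyl](triethylsilyloxy)methyl]octa-1,7-diyne-3,6-dione; 18 1-methoxy-1,3-bis(trimethylsilyloxy)buta-1,3-diene
Product: 21 (2S,3R)-1,4-bis(2-bromo-4,6-dihydroxyphenyl)-2-[(R)-(4-methoxyphenyl)(triethylsilyloxy)methyl]-3-[(R)-[4-(benzyloxy)phenyl](triethylsilyloxy)methyl]butane-1,4-dione, via bis-cycloadduct 19 (not isolated), via tetrakis(trimethylsilyl) aryl ether 20 (not isolated)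
Conditions: 18 (5 equiv), PhMe, 25 to 70 °C; then THF, aq. citric acid, 0 °C
Reagents that add atoms: none
Why: Each bromoalkynone, activated by the carbonyl on Cα and by bromine on Cβ, acts as the 2π partner of the electron-rich diene 18 in a normal-demand [4+2] cycloaddition; the 1,4-cyclohexadiene 19 so formed carries a mixed acetal carbon next to the acyl-bearing carbon and aromatizes by 1,4-loss of methanol to aryl silyl ether 20, whose four O–SiMe3 bonds are hydrolysed in the mildly acidic work-up. The closest known reaction type is the Diels–Alder addition of alkynyl ketones and esters to 1-alkoxy-1,3-bis(silyloxy)butadienes with aromatization to resorcinols, together with cycloadditions of 1-bromoalkynyl carbonyl compounds as dienophiles. Each of the two benzo rings is closed by an intermolecular [4+2] cycloaddition that forms C4a–C5 and C8–C8a in one ring-forming event, the alkyne supplying C4a and C8a and the diene C5 to C8, followed by aromatizing elimination. No stereocentre is created (the acetal carbons of 19 are transient), and the neutral thermal conditions should leave the silyl-protected, enolizable C2–C3–C3–C2 tetrad untouched. The only selectivity needed is regiochemical: the nucleophilic CH2 terminus of 18 must bond to the electrophilic bromine-bearing β-carbon (future C8a) and the ketene acetal carbon to the α-carbon (future C4a), which the polarization of the ynone and the larger HOMO coefficient at the CH2 terminus secure, so that OH arrives on C5 and C7 and bromine on C8a.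

Step 13
Reactants: 21 (2S,3R)-1,4-bis(2-bromo-4,6-dihydroxyphenyl)-2-[(R)-(4-methoxyphenyl)(triethylsilyloxy)methyl]-3-[(R)-[4-(benzyloxy)phenyl](triethylsilyloxy)methyl]butane-1,4-dione
Product: 22 (2S,3R)-1,4-bis[2,4-bis(benzyloxy)-6-bromophenyl]-2-[(R)-(4-methoxyphenyl)(triethylsilyloxy)methyl]-3-[(R)-[4-(benzyloxy)phenyl](triethylsilyloxy)methyl]butane-1,4-dione
Conditions: BnBr, K2CO3, Bu4NI (cat.), acetone, 50 °C
Reagents that add atoms: benzyl bromide, BrCc1ccccc1
Why: Williamson ether synthesis: carbonate deprotonates only the four phenols, which are benzylated, while the tertiary C3 hydrogens next to the twisted 2,6-disubstituted aryl ketones are not removed by this weak base, so neither loss of silanol nor epimerization should occur.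

Step 14
Reactants: 22 (2S,3R)-1,4-bis[2,4-bis(benzyloxy)-6-bromophenyl]-2-[(R)-(4-methoxyphenyl)(triethylsilyloxy)methyl]-3-[(R)-[4-(benzyloxy)phenyl](triethylsilyloxy)methyl]butane-1,4-dione
Product: 23 (2S,3R)-1,4-bis[2,4-bis(benzyloxy)-6-bromophenyl]-2-[(R)-hydroxy(4-methoxyphenyl)methyl]-3-[(R)-[4-(benzyloxy)phenyl](hydroxy)methyl]butane-1,4-dione
Conditions: HF·pyridine, pyridine, THF, 0 °C to rt
Reagents that add atoms: none
Why: Fluoride-mediated desilylation under pyridine-buffered, non-basic conditions frees both C2 hydroxyls without retro-aldol cleavage, elimination or ionization of the benzylic carbinols.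

Step 15
Reactants: 23 (2S,3R)-1,4-bis[2,4-bis(benzyloxy)-6-bromophenyl]-2-[(R)-hydroxy(4-methoxyphenyl)methyl]-3-[(R)-[4-(benzyloxy)phenyl](hydroxy)methyl]butane-1,4-dione
Product: 24 (2R,3S)-5,7-bis(benzyloxy)-3-[(2R,3R)-5,7-bis(benzyloxy)-2-[4-(benzyloxy)phenyl]-4-oxo-3,4-dihydro-2H-chromen-3-yl]-2-(4-methoxyphenyl)-2,3-dihydro-4H-chromen-4-one
Conditions: CuI (20 mol%), 3,4,7,8-tetramethyl-1,10-phenanthroline, Cs2CO3, PhMe, 80 °C
Reagents that add atoms: none
Why: Twofold intramolecular Ullmann-type C–O coupling (copper-catalysed O-arylation of an alcohol by an aryl bromide, assisted by the ortho carbonyl): each C2 oxygen displaces bromine on C8a of its own half in a six-membered closure, the C2–O bond is never broken, so C2 and C3 are retained and unit A closes 2,3-trans, unit B 2,3-cis.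

Step 16
Reactants: 24 (2R,3S)-5,7-bis(benzyloxy)-3-[(2R,3R)-5,7-bis(benzyloxy)-2-[4-(benzyloxy)phenyl]-4-oxo-3,4-dihydro-2H-chromen-3-yl]-2-(4-methoxyphenyl)-2,3-dihydro-4H-chromen-4-one
Product: 25 Sikokianin B, (2R,3S)-3-[(2R,3R)-5,7-dihydroxy-2-(4-hydroxyphenyl)-4-oxo-3,4-dihydro-2H-chromen-3-yl]-5,7-dihydroxy-2-(4-methoxyphenyl)-2,3-dihydro-4H-chromen-4-one
Conditions: H2 (1 atm), 10% Pd/C, EtOAc–MeOH, rt
Reagents that add atoms: none
Why: Catalytic hydrogenolysis of the five benzyl aryl ethers under neutral conditions should leave the methyl ether, the ketones and the base-labile 2,3-cis unit B unchanged.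

**Compound list**

1 | (R)-4-benzyl-1,3-oxazolidin-2-one | O=C1N[C@H](Cc2ccccc2)CO1 | starting material
2 | methyl 4-chloro-4-oxobutanoate | COC(=O)CCC(=O)Cl | starting material
3 | methyl 4-[(4R)-4-benzyl-2-oxo-1,3-oxazolidin-3-yl]-4-oxobutanoate | COC(=O)CCC(=O)N1[C@H](Cc2ccccc2)COC1=O | intermediate
4 | 4-(benzyloxy)benzaldehyde | O=Cc1ccc(OCc2ccccc2)cc1 | starting material
5 | methyl (3R,4R)-3-{[(4R)-4-benzyl-2-oxo-1,3-oxazolidin-3-yl]carbonyl}-4-[4-(benzyloxy)phenyl]-4-hydroxybutanoate (syn aldol adduct, not isolated) | COC(=O)C[C@@H](C(=O)N1[C@H](Cc2ccccc2)COC1=O)[C@@H](O)c1ccc(OCc2ccccc2)cc1 | intermediate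
6 | (4R)-4-benzyl-3-{[(2R,3R)-2-[4-(benzyloxy)phenyl]-5-oxooxolan-3-yl]carbonyl}-1,3-oxazolidin-2-one (2,3-trans lactone) | O=C([C@@H]1CC(=O)O[C@H]1c1ccc(OCc2ccccc2)cc1)N1[C@H](Cc2ccccc2)COC1=O | intermediate
7 | (2R,3R)-2-[4-(benzyloxy)phenyl]-5-oxooxolane-3-carboxylic acid | O=C(O)[C@@H]1CC(=O)O[C@H]1c1ccc(OCc2ccccc2)cc1 | intermediate
8 | 4-methoxybenzaldehyde | COc1ccc(C=O)cc1 | starting material
9 | (2R,3R,4S)-2-[4-(benzyloxy)phenyl]-4-[(R)-hydroxy(4-methoxyphenyl)methyl]-5-oxooxolane-3-carboxylic acid | COc1ccc([C@H](O)[C@H]2C(=O)O[C@@H](c3ccc(OCc4ccccc4)cc3)[C@@H]2C(=O)O)cc1 | intermediate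
10 | (2R,3R,4S)-2-[4-(benzyloxy)phenyl]-4-[(R)-hydroxy(4-methoxyphenyl)methyl]-N-methoxy-N-methyl-5-oxooxolane-3-carboxamide | COc1ccc([C@H](O)[C@H]2C(=O)O[C@@H](c3ccc(OCc4ccccc4)cc3)[C@@H]2C(=O)N(C)OC)cc1 | intermediate
11 | (2S,3R)-2-[(R)-hydroxy(4-methoxyphenyl)methyl]-3-[(R)-[4-(benzyloxy)phenyl](hydroxy)methyl]-N1,N4-dimethoxy-N1,N4-dimethylbutanediamide | COc1ccc([C@H](O)[C@@H](C(=O)N(C)OC)[C@@H](C(=O)N(C)OC)[C@@H](O)c2ccc(OCc3ccccc3)cc2)cc1 | intermediate
12 | (2S,3R)-2-[(R)-(4-methoxyphenyl)(triethylsilyloxy)methyl]-3-[(R)-[4-(benzyloxy)phenyl](triethylsilyloxy)methyl]-N1,N4-dimethoxy-N1,N4-dimethylbutanediamide | COc1ccc([C@H](O[Si](CC)(CC)CC)[C@@H](C(=O)N(C)OC)[C@@H](C(=O)N(C)OC)[C@@H](O[Si](CC)(CC)CC)c2ccc(OCc3ccccc3)cc2)cc1 | intermediate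
13 | ethynylmagnesium bromide | C#C[Mg]Br | starting material
14 | (4S,5R)-4-[(R)-(4-methoxyphenyl)(triethylsilyloxy)methyl]-5-[(R)-[4-(benzyloxy)phenyl](triethylsilyloxy)methyl]octa-1,7-diyne-3,6-dione | COc1ccc([C@H](O[Si](CC)(CC)CC)[C@@H](C(=O)C#C)[C@@H](C(=O)C#C)[C@@H](O[Si](CC)(CC)CC)c2ccc(OCc3ccccc3)cc2)cc1 | intermediate
15 | (4S,5R)-1,8-dibromo-4-[(R)-(4-methoxyphenyl)(triethylsilyloxy)methyl]-5-[(R)-[4-(benzyloxy)phenyl](triethylsilyloxy)methyl]octa-1,7-diyne-3,6-dione (key-step precursor) | COc1ccc([C@H](O[Si](CC)(CC)CC)[C@@H](C(=O)C#CBr)[C@@H](C(=O)C#CBr)[C@@H](O[Si](CC)(CC)CC)c2ccc(OCc3ccccc3)cc2)cc1 | intermediate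
16 | methyl acetoacetate | COC(=O)CC(C)=O | starting material
17 | methyl 3-(trimethylsilyloxy)but-2-enoate (E/Z mixture) | COC(=O)C=C(C)O[Si](C)(C)C | intermediate
18 | 1-methoxy-1,3-bis(trimethylsilyloxy)buta-1,3-diene | COC(O[Si](C)(C)C)=CC(=C)O[Si](C)(C)C | intermediate
19 | bis-cycloadduct: analogue of 21 in which each aryl group is 2-bromo-6-methoxy-4,6-bis(trimethylsilyloxy)cyclohexa-1,4-dien-1-yl (mixture at the two acetal carbons, not isolated) | COc1ccc([C@H](O[Si](CC)(CC)CC)[C@@H](C(=O)C2=C(Br)CC(O[Si](C)(C)C)=CC2(OC)O[Si](C)(C)C)[C@@H](C(=O)C2=C(Br)CC(O[Si](C)(C)C)=CC2(OC)O[Si](C)(C)C)[C@@H](O[Si](CC)(CC)CC)c2ccc(OCc3ccccc3)cc2)cc1 | intermediate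
20 | tetrakis(trimethylsilyl) aryl ether: analogue of 21 in which each aryl group is 2-bromo-4,6-bis(trimethylsilyloxy)phenyl (not isolated) | COc1ccc([C@H](O[Si](CC)(CC)CC)[C@@H](C(=O)c2c(O[Si](C)(C)C)cc(O[Si](C)(C)C)cc2Br)[C@@H](C(=O)c2c(O[Si](C)(C)C)cc(O[Si](C)(C)C)cc2Br)[C@@H](O[Si](CC)(CC)CC)c2ccc(OCc3ccccc3)cc2)cc1 | intermediate
21 | (2S,3R)-1,4-bis(2-bromo-4,6-dihydroxyphenyl)-2-[(R)-(4-methoxyphenyl)(triethylsilyloxy)methyl]-3-[(R)-[4-(benzyloxy)phenyl](triethylsilyloxy)methyl]butane-1,4-dione (key-step product) | COc1ccc([C@H](O[Si](CC)(CC)CC)[C@@H](C(=O)c2c(O)cc(O)cc2Br)[C@@H](C(=O)c2c(O)cc(O)cc2Br)[C@@H](O[Si](CC)(CC)CC)c2ccc(OCc3ccccc3)cc2)cc1 | intermediate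
22 | (2S,3R)-1,4-bis[2,4-bis(benzyloxy)-6-bromophenyl]-2-[(R)-(4-methoxyphenyl)(triethylsilyloxy)methyl]-3-[(R)-[4-(benzyloxy)phenyl](triethylsilyloxy)methyl]butane-1,4-dione | COc1ccc([C@H](O[Si](CC)(CC)CC)[C@@H](C(=O)c2c(OCc3ccccc3)cc(OCc3ccccc3)cc2Br)[C@@H](C(=O)c2c(OCc3ccccc3)cc(OCc3ccccc3)cc2Br)[C@@H](O[Si](CC)(CC)CC)c2ccc(OCc3ccccc3)cc2)cc1 | intermediate
23 | (2S,3R)-1,4-bis[2,4-bis(benzyloxy)-6-bromophenyl]-2-[(R)-hydroxy(4-methoxyphenyl)methyl]-3-[(R)-[4-(benzyloxy)phenyl](hydroxy)methyl]butane-1,4-dione | COc1ccc([C@H](O)[C@@H](C(=O)c2c(OCc3ccccc3)cc(OCc3ccccc3)cc2Br)[C@@H](C(=O)c2c(OCc3ccccc3)cc(OCc3ccccc3)cc2Br)[C@@H](O)c2ccc(OCc3ccccc3)cc2)cc1 | intermediate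
24 | (2R,3S)-5,7-bis(benzyloxy)-3-[(2R,3R)-5,7-bis(benzyloxy)-2-[4-(benzyloxy)phenyl]-4-oxo-3,4-dihydro-2H-chromen-3-yl]-2-(4-methoxyphenyl)-2,3-dihydro-4H-chromen-4-one | COc1ccc([C@@H]2Oc3cc(OCc4ccccc4)cc(OCc4ccccc4)c3C(=O)[C@H]2[C@H]2C(=O)c3c(OCc4ccccc4)cc(OCc4ccccc4)cc3O[C@H]2c2ccc(OCc3ccccc3)cc2)cc1 | intermediate
25 | Sikokianin B, (2R,3S)-3-[(2R,3R)-5,7-dihydroxy-2-(4-hydroxyphenyl)-4-oxo-3,4-dihydro-2H-chromen-3-yl]-5,7-dihydroxy-2-(4-methoxyphenyl)-2,3-dihydro-4H-chromen-4-one | COc1ccc([C@@H]2Oc3cc(O)cc(O)c3C(=O)[C@H]2[C@H]2C(=O)c3c(O)cc(O)cc3O[C@H]2c2ccc(O)cc2)cc1 | target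

**Step count and risk**

Total step count: 16. Longest linear sequence: 14 steps (steps 1 to 9 and 12 to 16); the diene is made in the two-step side branch, steps 10 and 11.

The three steps most likely to fail:

1. Step 12. The ketene acetal terminus of 18 may attack bromine instead of carbon (halogen transfer from the bromoalkyne), or add in conjugate fashion without ring closure. Aromatization may also partly proceed by loss of silanol in place of methanol, or a triethylsilyl ether may be lost. The fallback gives up ring construction and brings both rings in preformed. Commercial 1,3-bis(benzyloxy)-5-bromobenzene would be iodinated (N-iodosuccinimide, MeCN) between bromine and a benzyloxy group to 1,5-bis(benzyloxy)-3-bromo-2-iodobenzene F1. Selective iodine–magnesium exchange (iPrMgCl·LiCl, THF, −30 °C) would give [2,4-bis(benzyloxy)-6-bromophenyl]magnesium chloride F2, which would be acylated by both Weinreb amides of 12 (THF, −30 to 0 °C). The fallback sets out from 12 and returns to the route at 22.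

2. Step 15. Under carbonate at 80 °C the β-hydroxy ketones may fragment by retro-aldol cleavage or lose water, and the 2,3-cis unit B, once closed, may epimerize at C3 through enolization or ring opening. The fallback takes the ketones out of play during the coupling. Diol 23 would be reduced (LiBH4, THF, 0 °C) to 1,4-bis[2,4-bis(benzyloxy)-6-bromophenyl]-2-[(R)-hydroxy(4-methoxyphenyl)methyl]-3-[(R)-[4-(benzyloxy)phenyl](hydroxy)methyl]butane-1,4-diol F3, a mixture at the two new carbinol carbons that is of no consequence. The same CuI-catalysed closure, now free of enolizable and retro-aldol-prone groups, would give the penta-O-benzyl bis(flavan-4-ol) F4, and Dess–Martin periodinane (CH2Cl2, rt) would restore both C4 ketones. The fallback sets out from 23 and returns at 24.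

3. Step 4. Facial selectivity at the aldehyde carbon may be poor, so that the C2(A) epimer (syn carbinol) forms beside 9. The fallback sets C2(A) by C–H instead of C–C bond formation. The epimer mixture would be oxidized (Dess–Martin periodinane, CH2Cl2) to the single keto lactone (2R,3R,4S)-2-[4-(benzyloxy)phenyl]-4-(4-methoxybenzoyl)-5-oxooxolane-3-carboxylic acid F5. The ketone would then be reduced under non-chelating conditions (LiEt3BH, CeCl3, THF, −78 °C), the anti-selective protocol known for 2-substituted 3-keto esters, in which hydride attacks the conformer with opposed carbonyl dipoles from the side of the C3(A) hydrogen. The fallback sets out from 9 (as its mixture with the carbinol epimer) and returns at 9.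

**Further compounds**

F1 | step 12 | 1,5-bis(benzyloxy)-3-bromo-2-iodobenzene | Brc1cc(OCc2ccccc2)cc(OCc2ccccc2)c1I
F2 | step 12 | [2,4-bis(benzyloxy)-6-bromophenyl]magnesium chloride | Cl[Mg]c1c(Br)cc(OCc2ccccc2)cc1OCc1ccccc1
F3 | step 15 | 1,4-bis[2,4-bis(benzyloxy)-6-bromophenyl]-2-[(R)-hydroxy(4-methoxyphenyl)methyl]-3-[(R)-[4-(benzyloxy)phenyl](hydroxy)methyl]butane-1,4-diol (C2 and C3 as in 23, mixture at C1 and C4) | COc1ccc([C@H](O)[C@@H](C(O)c2c(OCc3ccccc3)cc(OCc3ccccc3)cc2Br)[C@@H](C(O)c2c(OCc3ccccc3)cc(OCc3ccccc3)cc2Br)[C@@H](O)c2ccc(OCc3ccccc3)cc2)cc1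
F4 | step 15 | penta-O-benzyl bis(flavan-4-ol), the C4,C4 diol corresponding to 24 (C2 and C3 of both units as in 24, mixture at both C4) | COc1ccc([C@@H]2Oc3cc(OCc4ccccc4)cc(OCc4ccccc4)c3C(O)[C@H]2[C@H]2C(O)c3c(OCc4ccccc4)cc(OCc4ccccc4)cc3O[C@H]2c2ccc(OCc3ccccc3)cc2)cc1
F5 | step 4 | (2R,3R,4S)-2-[4-(benzyloxy)phenyl]-4-(4-methoxybenzoyl)-5-oxooxolane-3-carboxylic acid | COc1ccc(C(=O)[C@H]2C(=O)O[C@@H](c3ccc(OCc4ccccc4)cc3)[C@@H]2C(=O)O)cc1
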